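**Plan**

- Labels: the carbons of ring A are called a to f in ring order; a carries the butanoyl group, b OH, c CH3, d OCH3, e the CH2 bridge and f OH. Ring B is the acetylfilicinic acid ring.
- Cuts: the CH2–ring B bond (quinone methide alkylation), the bond from carbon a to the acyl group (Friedel–Crafts), and inside ring A the bonds b–c, d–e and a–b (cyclobutenone/ynol ether benzannulation).
- Enabling feature: the oxygens on carbons b, d and f stand 1,3,5 on ring A and end as three different groups. They map onto the carbonyl oxygen and the 3-ethoxy group of a cyclobutenone and the oxygen of 1-methoxypropyne, so ring A emerges with free OH on b, OCH3 on d, OC2H5 on f and carbon a as its only CH.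
- Forward order: ring A is built first (steps 1–4), then sulfide to sulfone, butanoylation at carbon a and chelation-controlled de-ethylation at carbon f. Ring B, made separately by geminal C-methylation of 2,4,6-trihydroxyacetophenone, is attached last through the methylene on carbon e.
- Stereochemistry: the target has no stereocentre and no stereogenic double bond, so nothing has to be set.

Key step: step 4

Assumption: ring B is drawn as one enol tautomer and all tautomers of the β-triketone count as the same compound; ketene gas is generated as needed by pyrolysis of acetone.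

**Route**

Step 1
Reactants: 1 ethoxyacetylene; 2 chloromethyl phenyl sulfide
Product: 4 1-ethoxy-3-(phenylsulfanyl)prop-1-yne, via lithium ethoxyacetylide 3 (not isolated)
Conditions: n-BuLi, THF, −78 °C; then 2, DMPU, −78 °C → rt
Reagents that add atoms: none
Why: Deprotonation gives acetylide 3, and its bimolecular substitution on the α-chloro sulfide 2 (an activated electrophile, helped by DMPU) is a standard acetylide alkylation that keeps the acid-sensitive ynol ether under basic conditions throughout.

Step 2
Reactants: 4 1-ethoxy-3-(phenylsulfanyl)prop-1-yne
Product: 5 3-ethoxy-2-[(phenylsulfanyl)methyl]cyclobut-2-en-1-one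
Conditions: ketene (gas, excess, from acetone pyrolysis), CH2Cl2, 0 °C → rt
Reagents that add atoms: ketene, C=C=O
Why: This is the [2+2] cycloaddition of ketene to an ynol ether, the established entry to 3-alkoxycyclobutenones; the nucleophilic carbon of 4 remote from oxygen attacks the ketene carbonyl carbon, which places OC2H5 on ring carbon 3 and the thiomethyl arm on ring carbon 2 of the cyclobutenone, and the thioether does not react with ketene.

Step 3
Reactants: 6 2-bromo-1,1-dimethoxypropane
Product: 8 1-methoxypropyne, via 2-bromo-1-methoxyprop-1-ene 7 (not isolated)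
Conditions: NaNH2 (2.2 equiv), liquid NH3, −33 °C; pentane/ice-water work-up, distillation
Reagents that add atoms: none
Why: Twofold amide-induced β-elimination (methanol first, to 7, then HBr) is the transformation that turns haloacetaldehyde acetals into alkoxyacetylenes, and the product has no acetylenic hydrogen to consume further base.

Step 4
Reactants: 5 3-ethoxy-2-[(phenylsulfanyl)methyl]cyclobut-2-en-1-one; 8 1-methoxypropyne
Product: 13 5-ethoxy-3-methoxy-2-methyl-4-[(phenylsulfanyl)methyl]phenol, via vinylketene 9 (not isolated), via vinylcyclobutenone 10 (not isolated), via dienylketene 11 (not isolated), via cyclohexadienone 12 (not isolated)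
Conditions: 8 (2.5 equiv), toluene, sealed tube, 110 °C, then 140 °C
Reagents that add atoms: none
Why: Strain drives a four-electron electrocyclic opening of the bond between the carbonyl carbon and the CH2 carbon of 5 to vinylketene 9, whose ketene C=C adds ynol ether 8 in a [2+2] step to give 10 (bonds b–c and d–e of ring A); 10 reopens to dienylketene 11, which cyclises to 12 and tautomerises to phenol 13. The closest known reaction is the Danheiser benzannulation of cyclobutenones with alkoxyalkynes. Ring A closes by thermal six-electron electrocyclisation of the (3Z)-dienylketene, forming bond a–b, and aromatisation makes the sequence irreversible. No stereocentre results, since the racemic quaternary carbon of 10 is erased when 10 opens. The step needs regiocontrol in the [2+2] addition, and the polarisation of 8 supplies it: the methyl-bearing carbon remote from oxygen is the nucleophile toward the ketene carbon, which puts CH3 on carbon c and OCH3 on carbon d, while only the Z isomer of 11 can cyclise and reversible opening of 10 should funnel material through it. A methyl ynol ether cannot fragment by retro-ene loss of an alkene at these temperatures, excess 8 should outrun O-acylation of 13 by 9, and the thioether is a spectator.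

Step 5
Reactants: 13 5-ethoxy-3-methoxy-2-methyl-4-[(phenylsulfanyl)methyl]phenol
Product: 15 4-[(benzenesulfonyl)methyl]-5-ethoxy-3-methoxy-2-methylphenol, via sulfoxide 14 (not isolated)
Conditions: 30% aq. H2O2, (NH4)6Mo7O24·4H2O (cat.), EtOH, 0 °C → rt
Reagents that add atoms: hydrogen peroxide, OO
Why: (NH4)6Mo7O24-catalysed peroxide oxidation of a thioether to the sulfone through 14 is much faster than attack on the electron-rich phenol ring, and the sulfone is installed now because it is not acylated on sulfur, resists the Lewis acids of steps 6 and 7 better than the sulfide, and is the leaving group for step 9.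

Step 6
Reactants: 15 4-[(benzenesulfonyl)methyl]-5-ethoxy-3-methoxy-2-methylphenol
Product: 16 1-{3-[(benzenesulfonyl)methyl]-2-ethoxy-6-hydroxy-4-methoxy-5-methylphenyl}butan-1-one
Conditions: butanoyl chloride, TiCl4, CH2Cl2, −20 °C → rt
Reagents that add atoms: butanoyl chloride, CCCC(=O)Cl
Why: Friedel–Crafts acylation with TiCl4 bound at the phenol oxygen on carbon b should go to carbon a, the only unsubstituted ring carbon, which is ortho to the oxygens on carbons b and f and para to the methoxy group on carbon d; any chelation-assisted loss of the ethyl group on the carbon f oxygen here only anticipates step 7.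

Step 7
Reactants: 16 1-{3-[(benzenesulfonyl)methyl]-2-ethoxy-6-hydroxy-4-methoxy-5-methylphenyl}butan-1-one
Product: 17 1-{3-[(benzenesulfonyl)methyl]-2,6-dihydroxy-4-methoxy-5-methylphenyl}butan-1-one
Conditions: BCl3 (1 M in CH2Cl2, 3 equiv), CH2Cl2, −78 °C → 0 °C; aqueous work-up
Reagents that add atoms: none
Why: In this chelation-controlled ether cleavage, boron held at the ketone oxygen reaches only the ortho ethoxy group on carbon f and delivers chloride to its ethyl carbon, while the methoxy group on carbon d, para to the carbonyl, cannot chelate and should survive at low temperature; the sulfone is inert.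

Step 8
Reactants: 18 2,4,6-trihydroxyacetophenone
Product: 20 2-acetyl-3,5-dihydroxy-4,4-dimethylcyclohexa-2,5-dien-1-one (acetylfilicinic acid), via 3-methyl-2,4,6-trihydroxyacetophenone 19 (not isolated)
Conditions: NaOMe (3 equiv), MeI (2.1 equiv), MeOH, 0 °C → rt; then aq. HCl
Reagents that add atoms: iodomethane, CI
Why: Base-mediated C-methylation of the phloroglucinol polyanion is a known preparation of acetylfilicinic acid; after the first methylation (19) the same ring carbon is the most nucleophilic site, and the second methyl group there breaks aromaticity to leave the enolised β-triketone, the MeI being limited to curb further methylation.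

Step 9
Reactants: 17 1-{3-[(benzenesulfonyl)methyl]-2,6-dihydroxy-4-methoxy-5-methylphenyl}butan-1-one; 20 acetylfilicinic acid
Product: 22 2-acetyl-6-[(3-butanoyl-2,4-dihydroxy-6-methoxy-5-methylphenyl)methyl]-3,5-dihydroxy-4,4-dimethylcyclohexa-2,5-dien-1-one (target), via ortho-quinone methide 21 (not isolated)
Conditions: 20 (1.5 equiv), K2CO3 (3 equiv), DMF, rt → 40 °C; then 1 M HCl
Reagents that add atoms: none
Why: Base-induced 1,4-elimination of benzenesulfinate from the ortho-hydroxybenzyl sulfone gives quinone methide 21, and Michael addition of the only unsubstituted ring carbon of the acetylfilicinate anion with re-aromatisation of ring A forms the CH2–ring B bond; this is the established sulfone route to ortho-quinone methides trapped by 1,3-dicarbonyl nucleophiles, and C-alkylation is the thermodynamic outcome because O-adducts can revert to 21.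

**Compound list**

1 | ethoxyacetylene | CCOC#C | starting material
2 | chloromethyl phenyl sulfide | ClCSc1ccccc1 | starting material
3 | lithium ethoxyacetylide | [Li]C#COCC | intermediate
4 | 1-ethoxy-3-(phenylsulfanyl)prop-1-yne | CCOC#CCSc1ccccc1 | intermediate
5 | 3-ethoxy-2-[(phenylsulfanyl)methyl]cyclobut-2-en-1-one | CCOC1=C(CSc2ccccc2)C(=O)C1 | intermediate
6 | 2-bromo-1,1-dimethoxypropane (racemic) | COC(OC)C(C)Br | starting material
7 | 2-bromo-1-methoxyprop-1-ene (E/Z mixture) | COC=C(C)Br | intermediate
8 | 1-methoxypropyne | COC#CC | intermediate
9 | 3-ethoxy-2-[(phenylsulfanyl)methyl]buta-1,3-dien-1-one (vinylketene) | C=C(OCC)C(CSc1ccccc1)=C=O | intermediate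
10 | 4-(1-ethoxyethenyl)-3-methoxy-2-methyl-4-[(phenylsulfanyl)methyl]cyclobut-2-en-1-one (racemic) | CC1=C(OC)C(CSc2ccccc2)(C(=C)OCC)C1=O | intermediate
11 | (3Z)-5-ethoxy-3-methoxy-2-methyl-4-[(phenylsulfanyl)methyl]hexa-1,3,5-trien-1-one (dienylketene) | O=C=C(C)/C(OC)=C(/CSc1ccccc1)C(OCC)=C | intermediate
12 | 5-ethoxy-3-methoxy-2-methyl-4-[(phenylsulfanyl)methyl]cyclohexa-2,4-dien-1-one | CC1=C(OC)C(CSc2ccccc2)=C(OCC)CC1=O | intermediate
13 | 5-ethoxy-3-methoxy-2-methyl-4-[(phenylsulfanyl)methyl]phenol | Cc1c(O)cc(OCC)c(CSc2ccccc2)c1OC | intermediate
14 | 4-[(benzenesulfinyl)methyl]-5-ethoxy-3-methoxy-2-methylphenol (racemic at sulfur) | Cc1c(O)cc(OCC)c(CS(=O)c2ccccc2)c1OC | intermediate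
15 | 4-[(benzenesulfonyl)methyl]-5-ethoxy-3-methoxy-2-methylphenol | Cc1c(O)cc(OCC)c(CS(=O)(=O)c2ccccc2)c1OC | intermediate
16 | 1-{3-[(benzenesulfonyl)methyl]-2-ethoxy-6-hydroxy-4-methoxy-5-methylphenyl}butan-1-one | CCCC(=O)c1c(O)c(C)c(OC)c(CS(=O)(=O)c2ccccc2)c1OCC | intermediate
17 | 1-{3-[(benzenesulfonyl)methyl]-2,6-dihydroxy-4-methoxy-5-methylphenyl}butan-1-one | CCCC(=O)c1c(O)c(C)c(OC)c(CS(=O)(=O)c2ccccc2)c1O | intermediate
18 | 2,4,6-trihydroxyacetophenone | CC(=O)c1c(O)cc(O)cc1O | starting material
19 | 1-(2,4,6-trihydroxy-3-methylphenyl)ethan-1-one | CC(=O)c1c(O)cc(O)c(C)c1O | intermediate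
20 | 2-acetyl-3,5-dihydroxy-4,4-dimethylcyclohexa-2,5-dien-1-one (acetylfilicinic acid) | CC(=O)C1=C(O)C(C)(C)C(O)=CC1=O | intermediate
21 | 2-butanoyl-3-hydroxy-5-methoxy-4-methyl-6-methylidenecyclohexa-2,4-dien-1-one (ortho-quinone methide) | CCCC(=O)C1=C(O)C(C)=C(OC)C(=C)C1=O | intermediate
22 | 2-acetyl-6-[(3-butanoyl-2,4-dihydroxy-6-methoxy-5-methylphenyl)methyl]-3,5-dihydroxy-4,4-dimethylcyclohexa-2,5-dien-1-one | CCCC(=O)c1c(O)c(C)c(OC)c(CC2=C(O)C(C)(C)C(O)=C(C(C)=O)C2=O)c1O | target

**Step count**

Total: 9 steps. Longest linear sequence: 7 steps (1, 2, 4, 5, 6, 7, 9); steps 3 and 8 supply the two side fragments.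

**Steps most likely to fail**

Step 4. Opening 5 costs the vinylogous-ester conjugation of the 3-ethoxy enone and may need temperatures at which 8 oligomerises, the electron-rich benzylic sulfide of 13 ionises, or 13 is acylated on oxygen by 9. The fallback generates vinylketene 9 without the electrocyclic opening. It sets out from 5: aqueous LiOH in THF should cleave the four-membered ring at the carbonyl, as 3-alkoxycyclobutenones act as acylating agents toward oxygen nucleophiles, to give (2Z)-3-ethoxy-2-[(phenylsulfanyl)methyl]but-2-enoic acid F1. Oxalyl chloride with catalytic DMF then gives (2E)-3-ethoxy-2-[(phenylsulfanyl)methyl]but-2-enoyl chloride F2. Slow addition of F2 to Et3N and excess 8 in CH2Cl2 at 0 °C → rt effects 1,4-dehydrochlorination, the classical access to vinylketenes, so that 9 is intercepted by 8 as it forms. Brief warming to about 80 °C should then carry 10 through 11 and 12 to 13, where the route is rejoined.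

Step 7. The dealkylation may stall because boron is first captured between the oxygen on carbon b and the carbonyl, or it may lose selectivity and also remove the hindered methyl group from the oxygen on carbon d. The fallback gives up selectivity in the cleavage and recovers it in an alkylation. From 16, excess BBr3 (CH2Cl2, −78 °C → rt) removes both alkyl groups to give 1-{3-[(benzenesulfonyl)methyl]-2,4,6-trihydroxy-5-methylphenyl}butan-1-one F3. Trimethylsilyldiazomethane in toluene–methanol at 0 °C should then methylate only the hydroxyl on carbon d, the one phenol not hydrogen-bonded to the ketone and the most acidic because it is para to the acyl group. This returns 17 under conditions too mild to expel sulfinate.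

Step 9. In carbonate/DMF the quinone methide may form slowly from the acyl-stabilised phenoxide, may be captured on oxygen, or the methylene-bridged product may redistribute by retro-Michael cleavage toward symmetric dimers. The fallback moves the coupling to neutral, thermal conditions through a Mannich base. From 17, warming in neat morpholine should exchange sulfinate for the amine by elimination and aza-Michael addition, giving 1-{2,6-dihydroxy-4-methoxy-3-methyl-5-[(morpholin-4-yl)methyl]phenyl}butan-1-one F4. Heating F4 with 20 in refluxing ethanol then transfers the benzyl unit to the free ring carbon of 20 with loss of morpholine, the classical way of joining two phloroglucinol-type halves through a methylene group, and delivers 22.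

**Further compounds**

F1 | step 4 | (2Z)-3-ethoxy-2-[(phenylsulfanyl)methyl]but-2-enoic acid | CCO/C(C)=C(\CSc1ccccc1)C(=O)O
F2 | step 4 | (2E)-3-ethoxy-2-[(phenylsulfanyl)methyl]but-2-enoyl chloride | CCO/C(C)=C(\CSc1ccccc1)C(Cl)=O
F3 | step 7 | 1-{3-[(benzenesulfonyl)methyl]-2,4,6-trihydroxy-5-methylphenyl}butan-1-one | CCCC(=O)c1c(O)c(C)c(O)c(CS(=O)(=O)c2ccccc2)c1O
F4 | step 9 | 1-{2,6-dihydroxy-4-methoxy-3-methyl-5-[(morpholin-4-yl)methyl]phenyl}butan-1-one | CCCC(=O)c1c(O)c(C)c(OC)c(CN2CCOCC2)c1O
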